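**Plan**

- Tetralin numbering is used throughout: C1 aryl methine, C2/C3 the CH2OH-bearing carbons, C4 the CH2, C4a/C8a the fusion carbons of ring A, C6 OMe, C7/C8 OH.
- Retrosynthesis: the four O-benzyl bonds are cut first, then the C1–aryl bond (C1 carbinol plus guaiacol), then C4–C4a and C1–C8a together. This splits ring B into a C4a–C8a aryne of ring A and a trans-2,3-disubstituted cyclobutanone enolate that carries C1–C4.
- Enabling feature: C4a and C8a are adjacent ring A carbons that carry the two arms of ring B, and the C8 oxygen sits next to C8a. A C4a–C8a aryne is therefore polarised to take a carbon nucleophile at C4a and leave the anion at C8a for the carbonyl.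
- Forward: ring A is made as an ortho-silyl aryl triflate; the four-membered ring comes from a fumarate/ketene acetal [2+2]. Their union expands the cyclobutanone into ring B as a 1-tetralone. Reduction, Friedel–Crafts arylation at C1 and hydrogenolysis finish the route.
- Stereochemistry: C2 and C3 come from the menthyl-controlled [2+2] (trans from the fumarate) and are spectators afterwards. C1 is set last, by arylation of the C1 cation anti to the C2 substituent.

Key step: step 11

Assumption: the aluminium-promoted [2+2] of di-(−)-menthyl fumarate with ketene acetals is taken to give the (1S,2R) diester, so the (1R,2S) series needed here is entered from (+)-menthol; if the auxiliary induces the opposite sense, (−)-menthol replaces it and nothing else changes.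

**Route**

Step 1
Reactants: 1 2,3-dihydroxy-4-methoxybenzaldehyde
Product: 2 2,3-bis(benzyloxy)-4-methoxybenzaldehyde
Conditions: BnBr (2.5 equiv), K2CO3 (3 equiv), DMF, 60 °C
Reagents that add atoms: benzyl bromide, BrCc1ccccc1
Why: Williamson etherification of both phenols (the chelated 2-OH included, given excess base and heating) should install the benzyl groups that leave in the final hydrogenolysis.

Step 2
Reactants: 2 2,3-bis(benzyloxy)-4-methoxybenzaldehyde
Product: 4 2,3-bis(benzyloxy)-4-methoxyphenol, via aryl formate 3 (not isolated)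
Conditions: mCPBA, CH2Cl2, 0 °C to rt; then K2CO3 (cat.), MeOH, rt
Reagents that add atoms: 3-chloroperoxybenzoic acid (mCPBA), OOC(=O)c1cccc(Cl)c1
Why: Baeyer–Villiger (Dakin-type) oxidation, in which the ortho- and para-alkoxy groups make the aryl group migrate in preference to hydride, followed by methanolysis of the formate, should free the phenol oxygen on the future C8a.

Step 3
Reactants: 4 2,3-bis(benzyloxy)-4-methoxyphenol
Product: 5 2,3-bis(benzyloxy)-6-bromo-4-methoxyphenol
Conditions: NBS, i-Pr2NH (10 mol %), CH2Cl2, 0 °C
Reagents that add atoms: N-bromosuccinimide, O=C1CCC(=O)N1Br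
Why: electrophilic aromatic bromination, in which the free hydroxyl is the strongest donor, its para position is blocked by OMe and the amine-mediated NBS conditions deliver bromine ortho to OH, should place the halogen on the future C4a and not on the CH next to OMe.

Step 4
Reactants: 5 2,3-bis(benzyloxy)-6-bromo-4-methoxyphenol
Product: 8 2,3-bis(benzyloxy)-4-methoxy-6-(trimethylsilyl)phenyl trifluoromethanesulfonate, via aryl trimethylsilyl ether 6 (not isolated), via lithium 2-silylphenoxide 7 (not isolated)
Conditions: HMDS, THF, 65 °C, evaporate; n-BuLi, THF, −78 °C; Tf2O, −78 °C to rt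
Reagents that add atoms: hexamethyldisilazane, C[Si](C)(C)N[Si](C)(C)C; trifluoromethanesulfonic anhydride, O=S(=O)(OS(=O)(=O)C(F)(F)F)C(F)(F)F
Why: O-silylation, bromine–lithium exchange and the anionic 1,3 O-to-C silyl shift (retro-Brook rearrangement) should put SiMe3 on C4a, and O-triflation of the resulting lithium phenoxide completes the ortho-silyl aryl triflate, the standard fluoride-triggered aryne precursor.

Step 5
Reactants: 9 (+)-menthol; 10 fumaric acid
Product: 11 di-(+)-menthyl fumarate
Conditions: 9 (2.2 equiv per 10), TsOH·H2O (cat.), toluene, reflux, Dean–Stark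
Reagents that add atoms: (+)-menthol (second equivalent of 9), CC(C)[C@H]1CC[C@H](C)C[C@@H]1O
Why: twofold Fischer esterification, in which each carboxyl group of the diacid takes up one molecule of menthol and azeotropic removal of the two equivalents of water drives the equilibrium, should give the diester with the E geometry of the acid retained.

Step 6
Reactants: 11 di-(+)-menthyl fumarate; 12 ketene diethyl acetal
Product: 13 bis[(1S,2R,5S)-2-isopropyl-5-methylcyclohexyl] (1R,2S)-3,3-diethoxycyclobutane-1,2-dicarboxylate
Conditions: Et2AlCl (2 equiv), toluene, −78 °C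
Reagents that add atoms: none
Why: Lewis acid-promoted [2+2] cycloaddition of a ketene acetal to a fumarate (Michael addition, then ring closure of the zwitterion) keeps the esters trans, and the aluminium-bound menthyl esters shield one alkene face, so both ring stereocentres are set under auxiliary control.

Step 7
Reactants: 13 the dimenthyl cyclobutanedicarboxylate
Product: 14 [(1R,2R)-3,3-diethoxycyclobutane-1,2-diyl]dimethanol
Conditions: LiAlH4, THF, 0 °C to rt
Reagents that add atoms: none
Why: hydride reduction of both esters to primary alcohols should release the auxiliary as recoverable (+)-menthol while the ketal and the two stereocentres stay untouched.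

Step 8
Reactants: 14 [(1R,2R)-3,3-diethoxycyclobutane-1,2-diyl]dimethanol
Product: 15 (2R,3R)-2,3-bis(benzyloxymethyl)-1,1-diethoxycyclobutane
Conditions: NaH (2.5 equiv), BnBr (2.5 equiv), Bu4NI (cat.), THF/DMF, 0 °C to rt
Reagents that add atoms: benzyl bromide, BrCc1ccccc1
Why: Williamson etherification of the two primary alkoxides should give ethers that are inert to base, fluoride and hydride and fall off together with the aryl benzyl ethers at the end.

Step 9
Reactants: 15 (2R,3R)-2,3-bis(benzyloxymethyl)-1,1-diethoxycyclobutane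
Product: 16 (2R,3R)-2,3-bis(benzyloxymethyl)cyclobutan-1-one
Conditions: 0.5 M aq. H2SO4, MeCN, rt
Reagents that add atoms: water, O
Why: acid-catalysed ketal hydrolysis under conditions mild enough that the β-benzyloxy ketone should neither eliminate nor epimerise, the trans isomer being in any case the more stable one.

Step 10
Reactants: 16 (2R,3R)-2,3-bis(benzyloxymethyl)cyclobutan-1-one
Product: 18 {[(3R,4R)-3,4-bis(benzyloxymethyl)cyclobut-1-en-1-yl]oxy}trimethylsilane, via lithium enolate 17 (not isolated)
Conditions: LiN(i-Pr)2 (LDA), Me3SiCl, THF, −78 °C (in situ quench); Et3N, pentane, filtration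
Reagents that add atoms: chlorotrimethylsilane, C[Si](C)(C)Cl
Why: kinetic enolisation at the unsubstituted, less hindered CH2 with immediate O-silylation (enol silane formation under internal-quench conditions) should outrun self-aldol of the strained ketone, leave C2–H and both stereocentres untouched and give an amine-free, regiodefined enolate equivalent.

Step 11
Reactants: 8 2,3-bis(benzyloxy)-4-methoxy-6-(trimethylsilyl)phenyl trifluoromethanesulfonate; 18 {[(3R,4R)-3,4-bis(benzyloxymethyl)cyclobut-1-en-1-yl]oxy}trimethylsilane
Product: 23 (2R,3R)-7,8-bis(benzyloxy)-2,3-bis(benzyloxymethyl)-6-methoxy-3,4-dihydronaphthalen-1(2H)-one, via aryne 19 (not isolated), via caesium enolate 20 (not isolated), via benzocyclobutenoxide 21 (not isolated), via ring-expanded dienolate 22 (not isolated)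
Conditions: CsF (3 equiv), 18-crown-6, THF, 0 °C to rt, slow addition of 8 to 18 (1.5 equiv); then aq. NH4Cl
Reagents that add atoms: none
Why: Proposed new method: fluoride strips both silyl groups, so aryne 19 and naked enolate 20 meet without amine or proton donors; the enolate CH carbon (future C4) adds to C4a, the aryl anion left at C8a closes onto the strained and therefore unusually electrophilic cyclobutanone carbonyl to give benzocyclobutenoxide 21, and cleavage of the C1–C4 bond shared by the two four-membered rings releases both ring strains and gives ring B as the arene-conjugated dienolate 22, protonated at C4 on work-up (a direct [2+2] of the aryne with the enol silane followed by desilylation would converge on the same alkoxide). The closest known reaction types are the arynic condensation of ketone enolates (benzocyclobutenoxide formation and fragmentation to two-carbon ring-expanded benzocycloalkenones), the aryne acyl-alkylation of β-ketoesters and the [2+2] of arynes with ketene acetals, none of them shown for a cyclobutanone enolate. Ring B is closed by the sequence C-arylation, 4-exo-trig addition of the aryl anion to C=O and alkoxide fragmentation, so the six-membered ring arises by two-carbon expansion of the four-membered ring and not by a direct six-ring closure. No stereocentre is created: C2 and C3 are spectators that are never deprotonated (C2 belongs to neither enolate), and the transient centres of 21 vanish in the fragmentation. The step needs regioselective capture of the aryne, secured by the inductively withdrawing C8 benzyloxy group, which sends the nucleophile to the remote C4a and lets the anion develop at C8a ortho to oxygen, and it needs the CH2-derived carbon to be the nucleophile, which the enol silane 18 fixes in advance. C- over O-arylation is expected from the soft character of the aryne, and slow addition of 8 to an excess of 18 should keep dienolate 22 from being arylated a second time.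

Step 12
Reactants: 23 the tetralone
Product: 24 (2R,3R)-7,8-bis(benzyloxy)-2,3-bis(benzyloxymethyl)-6-methoxy-1,2,3,4-tetrahydronaphthalen-1-ol (C1 epimers)
Conditions: NaBH4, MeOH/THF, 0 °C to rt
Reagents that add atoms: none
Why: borohydride reduction of the aryl ketone should give the benzylic alcohol, whose C1 configuration is of no consequence because C1 is ionised in the next step.

Step 13
Reactants: 24 the C1 carbinol; 25 guaiacol
Product: 26 4-[(1S,2R,3R)-7,8-bis(benzyloxy)-2,3-bis(benzyloxymethyl)-6-methoxy-1,2,3,4-tetrahydronaphthalen-1-yl]-2-methoxyphenol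
Conditions: 25 (5 equiv), TsOH·H2O (10 mol %), HFIP, 0 °C to rt
Reagents that add atoms: none
Why: Friedel–Crafts alkylation through the C1 benzylic cation (stabilised by the para C6 methoxy and ortho C8 benzyloxy groups), in which guaiacol reacts at the carbon para to its free OH, the stronger donor, and attacks the face opposite the C2 substituent, should set C1 as S (1,2-trans), reinforced by reversibility towards the all-equatorial product.

Step 14
Reactants: 26 the tetrabenzyl ether
Product: 27 (1S,2R,3R)-1-(4-hydroxy-3-methoxyphenyl)-2,3-bis(hydroxymethyl)-6-methoxy-1,2,3,4-tetrahydronaphthalene-7,8-diol (CNP0219328.1)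
Conditions: H2 (1 atm), Pd/C, EtOAc/MeOH, rt
Reagents that add atoms: none
Why: hydrogenolysis of the two aryl and two alkyl benzyl ethers should unveil the target, the diarylmethine C1–aryl bond and the three stereocentres being inert to these conditions.

**Compound list**

1 | 2,3-dihydroxy-4-methoxybenzaldehyde | COc1ccc(C=O)c(O)c1O | starting material
2 | 2,3-bis(benzyloxy)-4-methoxybenzaldehyde | COc1ccc(C=O)c(OCc2ccccc2)c1OCc1ccccc1 | intermediate
3 | 2,3-bis(benzyloxy)-4-methoxyphenyl formate | COc1ccc(OC=O)c(OCc2ccccc2)c1OCc1ccccc1 | intermediate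
4 | 2,3-bis(benzyloxy)-4-methoxyphenol | COc1ccc(O)c(OCc2ccccc2)c1OCc1ccccc1 | intermediate
5 | 2,3-bis(benzyloxy)-6-bromo-4-methoxyphenol | COc1cc(Br)c(O)c(OCc2ccccc2)c1OCc1ccccc1 | intermediate
6 | [2,3-bis(benzyloxy)-6-bromo-4-methoxyphenoxy]trimethylsilane | COc1cc(Br)c(O[Si](C)(C)C)c(OCc2ccccc2)c1OCc1ccccc1 | intermediate
7 | lithium 2,3-bis(benzyloxy)-4-methoxy-6-(trimethylsilyl)phenoxide | [Li+].COc1cc([Si](C)(C)C)c([O-])c(OCc2ccccc2)c1OCc1ccccc1 | intermediate
8 | 2,3-bis(benzyloxy)-4-methoxy-6-(trimethylsilyl)phenyl trifluoromethanesulfonate (OTf on C8a, SiMe3 on C4a) | COc1cc([Si](C)(C)C)c(OS(=O)(=O)C(F)(F)F)c(OCc2ccccc2)c1OCc1ccccc1 | intermediate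
9 | (+)-menthol, (1S,2R,5S)-2-isopropyl-5-methylcyclohexan-1-ol | CC(C)[C@H]1CC[C@H](C)C[C@@H]1O | starting material
10 | fumaric acid | OC(=O)/C=C/C(=O)O | starting material
11 | di-(+)-menthyl fumarate | CC(C)[C@H]1CC[C@H](C)C[C@@H]1OC(=O)/C=C/C(=O)O[C@H]1C[C@@H](C)CC[C@@H]1C(C)C | intermediate
12 | ketene diethyl acetal (1,1-diethoxyethene) | C=C(OCC)OCC | starting material
13 | bis[(1S,2R,5S)-2-isopropyl-5-methylcyclohexyl] (1R,2S)-3,3-diethoxycyclobutane-1,2-dicarboxylate | CCOC1(OCC)C[C@@H](C(=O)O[C@H]2C[C@@H](C)CC[C@@H]2C(C)C)[C@@H]1C(=O)O[C@H]1C[C@@H](C)CC[C@@H]1C(C)C | intermediate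
14 | [(1R,2R)-3,3-diethoxycyclobutane-1,2-diyl]dimethanol | CCOC1(OCC)C[C@@H](CO)[C@@H]1CO | intermediate
15 | (2R,3R)-2,3-bis(benzyloxymethyl)-1,1-diethoxycyclobutane | CCOC1(OCC)C[C@@H](COCc2ccccc2)[C@@H]1COCc1ccccc1 | intermediate
16 | (2R,3R)-2,3-bis(benzyloxymethyl)cyclobutan-1-one | O=C1C[C@@H](COCc2ccccc2)[C@@H]1COCc1ccccc1 | intermediate
17 | lithium (3R,4R)-3,4-bis(benzyloxymethyl)cyclobut-1-en-1-olate | [Li+].[O-]C1=C[C@@H](COCc2ccccc2)[C@@H]1COCc1ccccc1 | intermediate
18 | {[(3R,4R)-3,4-bis(benzyloxymethyl)cyclobut-1-en-1-yl]oxy}trimethylsilane | C[Si](C)(C)OC1=C[C@@H](COCc2ccccc2)[C@@H]1COCc1ccccc1 | intermediate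
19 | 3,4-bis(benzyloxy)-5-methoxybenzyne (aryne carbons are C4a and C8a) | COC1=CC#CC(OCc2ccccc2)=C1OCc1ccccc1 | intermediate
20 | caesium (3R,4R)-3,4-bis(benzyloxymethyl)cyclobut-1-en-1-olate | [Cs+].[O-]C1=C[C@@H](COCc2ccccc2)[C@@H]1COCc1ccccc1 | intermediate
21 | caesium alkoxide of the cis-fused benzocyclobutenol–cyclobutane adduct (C1 bonded to O, C8a, C2 and C4; C4 bonded to C4a; arene anti to the C3 substituent) | [Cs+].[O-][C@@]12c3c(OCc4ccccc4)c(OCc4ccccc4)c(OC)cc3[C@@H]1[C@@H](COCc1ccccc1)[C@@H]2COCc1ccccc1 | intermediate
22 | caesium dienolate of 23 (C1 enolate oxygen conjugated through C8a–C4a with the C4 carbanion) | [Cs+].[O-]C1=C2C(OCc3ccccc3)=C(OCc3ccccc3)C(OC)=CC2=C[C@@H](COCc2ccccc2)[C@@H]1COCc1ccccc1 | intermediate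
23 | (2R,3R)-7,8-bis(benzyloxy)-2,3-bis(benzyloxymethyl)-6-methoxy-3,4-dihydronaphthalen-1(2H)-one | COc1cc2C[C@@H](COCc3ccccc3)[C@H](COCc3ccccc3)C(=O)c2c(OCc2ccccc2)c1OCc1ccccc1 | intermediate
24 | (2R,3R)-7,8-bis(benzyloxy)-2,3-bis(benzyloxymethyl)-6-methoxy-1,2,3,4-tetrahydronaphthalen-1-ol (C1 epimers) | COc1cc2C[C@@H](COCc3ccccc3)[C@H](COCc3ccccc3)C(O)c2c(OCc2ccccc2)c1OCc1ccccc1 | intermediate
25 | guaiacol (2-methoxyphenol) | COc1ccccc1O | starting material
26 | 4-[(1S,2R,3R)-7,8-bis(benzyloxy)-2,3-bis(benzyloxymethyl)-6-methoxy-1,2,3,4-tetrahydronaphthalen-1-yl]-2-methoxyphenol | COc1cc([C@H]2c3c(cc(OC)c(OCc4ccccc4)c3OCc3ccccc3)C[C@@H](COCc3ccccc3)[C@@H]2COCc2ccccc2)ccc1O | intermediate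
27 | (1S,2R,3R)-1-(4-hydroxy-3-methoxyphenyl)-2,3-bis(hydroxymethyl)-6-methoxy-1,2,3,4-tetrahydronaphthalene-7,8-diol | COc1cc([C@H]2c3c(cc(OC)c(O)c3O)C[C@@H](CO)[C@@H]2CO)ccc1O | target

**Step count**

Total: 14 steps. Longest linear sequence: 10 steps (steps 5 to 14, from (+)-menthol and fumaric acid); the ring A branch (steps 1 to 4) joins at step 11.

**Steps most likely to fail, with fallbacks**

1. Step 11 (proposed new method).
   - What may go wrong: the C8a aryl anion may be protonated before it closes onto the carbonyl (plain α-arylation); the enolate may be arylated on oxygen; the aryne may undergo an ene reaction with the enol silane; the product dienolate may be arylated again; proton transfer from C2 to the C4 anion may give the C1–C2 enolate, which could expel benzyloxide from the C2 side chain.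
   - Fallback (known chemistry only), setting out from 8, 12 and 11 and returning at 27: 8 would be treated with CsF in MeCN in the presence of 12. The regioselective aryne–ketene acetal [2+2] (CH2 carbon to C4a) should give benzocyclobutenone diethyl ketal F1. Mild aqueous acid would convert it into benzocyclobutenone F2, and NaBH4 would reduce that to benzocyclobutenol F3. Heating F3 with 11 in toluene should open the four-membered ring to the E-hydroxy-o-quinodimethane. Diels–Alder addition to the fumarate then builds ring B through the C1–C2 and C3–C4 bonds instead, giving hydroxy diester F4 (2,3-trans from the fumarate). The facial preference of the menthyl esters would have to be established, with the unwanted diastereomer removed by crystallisation or the antipodal fumarate used. Friedel–Crafts arylation of F4 with 25 as in step 13 should give aryl diester F5, LiAlH4 reduction should give diol F6, and hydrogenolysis of its two benzyl ethers would give 27.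

2. Step 13.
   - What may go wrong: guaiacol may attack through the carbon para to OMe or ortho to OH; the C1 cation may be captured by the oxygen of the C3 benzyloxymethyl group with loss of benzyl (bridged ether); proton loss from C2 to the C1=C2 alkene would erode the C2 centre.
   - Fallback, setting out from 24 and returning at 27: 24 would be converted in situ (MsCl, Et3N, −20 °C) into benzylic mesylate F7. Nickel-catalysed Negishi arylation (NiBr2·glyme, bipyridine-type ligand) with [4-(benzyloxy)-3-methoxyphenyl]zinc iodide, made from 1-(benzyloxy)-4-bromo-2-methoxybenzene, would follow. The C–Zn bond fixes the aryl regiochemistry, and the benzylic intermediate should be captured anti to the C2 substituent. This would give pentabenzyl ether F8, whose hydrogenolysis under the conditions of step 14 gives 27.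

3. Step 3.
   - What may go wrong: bromination at the CH next to OMe, double bromination, or oxidation of the electron-rich para-methoxyphenol to a quinone.
   - Fallback, setting out from 4 and returning at 8: 4 would be carbamoylated with isopropyl isocyanate (Et3N) to N-isopropyl carbamate F9. Transient N-silylation (Me3SiOTf, TMEDA), n-BuLi at −78 °C and Me3SiCl would follow; this directed ortho metalation has only one ortho C–H available and should give silyl carbamate F10. Et2NH/DBU in MeCN would cleave the carbamate to silylphenol F11, and PhNTf2 would triflate it in the same pot to 8.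

**Further compounds**

F1 | step 11 | 4,5-bis(benzyloxy)-7,7-diethoxy-3-methoxybicyclo[4.2.0]octa-1,3,5-triene | CCOC1(OCC)Cc2cc(OC)c(OCc3ccccc3)c(OCc3ccccc3)c21
F2 | step 11 | 4,5-bis(benzyloxy)-3-methoxybicyclo[4.2.0]octa-1,3,5-trien-7-one | COc1cc2CC(=O)c2c(OCc2ccccc2)c1OCc1ccccc1
F3 | step 11 | 4,5-bis(benzyloxy)-3-methoxybicyclo[4.2.0]octa-1,3,5-trien-7-ol (racemic) | COc1cc2CC(O)c2c(OCc2ccccc2)c1OCc1ccccc1
F4 | step 11 | bis[(1S,2R,5S)-2-isopropyl-5-methylcyclohexyl] (2S,3R)-7,8-bis(benzyloxy)-1-hydroxy-6-methoxy-1,2,3,4-tetrahydronaphthalene-2,3-dicarboxylate (C1 epimers) | COc1cc2C[C@@H](C(=O)O[C@H]3C[C@@H](C)CC[C@@H]3C(C)C)[C@H](C(=O)O[C@H]3C[C@@H](C)CC[C@@H]3C(C)C)C(O)c2c(OCc2ccccc2)c1OCc1ccccc1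
F5 | step 11 | bis[(1S,2R,5S)-2-isopropyl-5-methylcyclohexyl] (1S,2R,3R)-7,8-bis(benzyloxy)-1-(4-hydroxy-3-methoxyphenyl)-6-methoxy-1,2,3,4-tetrahydronaphthalene-2,3-dicarboxylate | COc1cc([C@H]2c3c(cc(OC)c(OCc4ccccc4)c3OCc3ccccc3)C[C@@H](C(=O)O[C@H]3C[C@@H](C)CC[C@@H]3C(C)C)[C@@H]2C(=O)O[C@H]2C[C@@H](C)CC[C@@H]2C(C)C)ccc1O
F6 | step 11 | 4-[(1S,2R,3R)-7,8-bis(benzyloxy)-2,3-bis(hydroxymethyl)-6-methoxy-1,2,3,4-tetrahydronaphthalen-1-yl]-2-methoxyphenol | COc1cc([C@H]2c3c(cc(OC)c(OCc4ccccc4)c3OCc3ccccc3)C[C@@H](CO)[C@@H]2CO)ccc1O
F7 | step 13 | (2R,3R)-7,8-bis(benzyloxy)-2,3-bis(benzyloxymethyl)-6-methoxy-1,2,3,4-tetrahydronaphthalen-1-yl methanesulfonate (C1 epimers) | COc1cc2C[C@@H](COCc3ccccc3)[C@H](COCc3ccccc3)C(OS(C)(=O)=O)c2c(OCc2ccccc2)c1OCc1ccccc1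
F8 | step 13 | (1S,2R,3R)-7,8-bis(benzyloxy)-1-[4-(benzyloxy)-3-methoxyphenyl]-2,3-bis(benzyloxymethyl)-6-methoxy-1,2,3,4-tetrahydronaphthalene | COc1cc([C@H]2c3c(cc(OC)c(OCc4ccccc4)c3OCc3ccccc3)C[C@@H](COCc3ccccc3)[C@@H]2COCc2ccccc2)ccc1OCc1ccccc1
F9 | step 3 | 2,3-bis(benzyloxy)-4-methoxyphenyl N-isopropylcarbamate | COc1ccc(OC(=O)NC(C)C)c(OCc2ccccc2)c1OCc1ccccc1
F10 | step 3 | 2,3-bis(benzyloxy)-4-methoxy-6-(trimethylsilyl)phenyl N-isopropylcarbamate | COc1cc([Si](C)(C)C)c(OC(=O)NC(C)C)c(OCc2ccccc2)c1OCc1ccccc1
F11 | step 3 | 2,3-bis(benzyloxy)-4-methoxy-6-(trimethylsilyl)phenol | COc1cc([Si](C)(C)C)c(O)c(OCc2ccccc2)c1OCc1ccccc1
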